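G rose and then fell in the midnight run, and the flask asked about has the same charge, so I read that run.

| flask | Q | L | remark | time |
|---|---|---|---|---|
| midnight | 1 M | 2 M | the very flask that is asked about, followed so far |  |
| winter | 2 M | 2 M | run made earlier |  |
| flask | 1.0 M | 2.00 M |  | 40 min |

| midnight: time / min | midnight: G / % | winter: time / min | winter: G / % |
|---|---|---|---|
| 1.00 | 29 | 1.00 | 27 |
| 2.00 | 52 | 2.00 | 43 |
| 3.00 | 65 | 5.00 | 53 |
| 6.00 | 65 | 10.0 | 38 |
| 12.0 | 39 | 20.0 | 14 |
| 20.0 | 18 | 40.0 | 3 |

(standard deviation of a reading: 2 percentage points)

1. the best time, 40 min at the latest, for G
2. the amount of G, in percent of the Q charged, at that time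



I worked with the fraction left. I treated the stretch from 12.0 min to 20.0 min as pure loss of G, and the fraction left there gave a fall of 0.0966 min⁻¹. Carried back to the start at that rate, the reading of 39 % becomes 124 % of the charge, above the charge itself, and that excess measures what was lost while G was being made. For a plain chain from Q through G to a loss, one minus the inverse of that figure gives 0.196, my loss number: the fraction of G lost per minute over the fraction of Q turned into G per minute, as read from the midnight run.

Raised to the power of itself over one minus itself, this number gives the peak as a share of the G made in total, 67.2 %. With the fall it puts that peak at 4.11 min, between the two equal readings. One number was not enough for the start, though: it gives 37.0 % at 1.00 min, more than the 29 % read, which points to a lag, an induction period.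

The forecast said of the midnight run that “that run answers the question directly” and gave 4.4 min (range 3.8 min to 5 min) and 68 % (range 65 % to 71 %). My own time is earlier and my height lower.

The simulation gave 66.5 % at 4.17 min.

    Q → X (k = 0.0103 s⁻¹)
    L → J (k = 0.00721 s⁻¹)
    X + J → G (k = 1.15 M⁻¹ s⁻¹)
    2 J → Z (k = 2.15 M⁻¹ s⁻¹)
    G → E (k = 0.00175 s⁻¹)

At 1.61 min in the flask, the half-life of L on the path to J was 1.6 min, shorter than the 6.6 min of G on the path to E. E and G together came to 99.9 % at 40.0 min in the flask and to 69.1 % in the neighbour charged with 0.80 M of L, so my height of 67.2 %, held over for that neighbour as an estimate, gives it 46.5 %, and it peaked at 43.6 %.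

The runs are simulated from invented constants, noise included.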